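**Remark (assumption).** The target has no stereocentre and no hindered axis, so it is achiral. "Single enantiomer" is therefore read as "the constitution given", and no asymmetric step is needed. Flavone numbering (O1, C2, C3, C4, C4a, C5–C8, C8a; B ring C1'–C6') is used throughout.

## The problem

- The A ring of the flavone carries no hydrogen: C5, C6, C7 and C8 bear OMe, C8a bears the ring oxygen O1, and C4a bears the C4 carbonyl.
- No cheap building block has five contiguous C–O carbons on one benzene ring. The o-hydroxyacetophenone that the classical flavone syntheses start from is itself the end of a multi-step arene oxygenation sequence.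
- The B ring holds one free phenol (3'-OH) among six methyl ethers. This oxygen must be differentiated from the start and masked through any O-methylation.
- The C ring is easy to close but fragile: C2 is electrophilic, C2=C3 can be reduced, the 5-OMe peri to C4=O is cleaved by Lewis acids, and a 5-OH is chelated and slow to alkylate.
- There is no stereocentre to set. The only ones on the way (C4 of 11, C4a of 13) are racemic and transient.
- The feature that makes the key step possible: C5–C6–C7–C8 is a chain of four sp2 carbons, each bearing one oxygen, with the C5 and C8 oxygens para to each other. This is the C4O4 core of squaric acid.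
- The other two A-ring carbons, C4a and C8a, are the C5=C6 enol-ether double bond of a 2-aryl-4H-pyran-4-one, whose C6–H is its only α-oxy vinylic C–H.
- Because the C4 unit is symmetric end to end, the pyranone may be joined through either carbon of that C=C and the same flavone results.

## Retrosynthesis

**16 ⇒ 15.** The 3'-O–benzyl bond is cut. Target 16 comes from benzyl ether 15 by hydrogenolysis. Benzyl is chosen because it should survive amide bases, 140 °C and K2CO3/Me2SO4, and it leaves under neutral conditions; a Lewis-acid deprotection would also take the 5-OMe. The forward step must spare C2=C3.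

**15 ⇒ 14.** The O–CH3 bonds at C5 and C8 are cut, which exposes hydroquinone 14, the native product of a squarate ring expansion. Methylating the carbinol before the ring expansion is rejected, because strong methylating agents O-alkylate the pyranone carbonyl. The forward step must methylate the chelated C5–OH fully and exclude air.

**14 ⇒ 11 (key).** The C4a–C5 bond is cut and C5 is reconnected to C8, so the hexasubstituted benzene ring becomes the four-membered ring of cyclobutenone 11, attached to a pyranone. Cutting the C ring instead, as classical routes do, leaves the A-ring problem untouched. The precursor has one ring fewer and consists of two simple pieces. The forward reaction is a thermal 4π opening, 6π closure and tautomerization, passing through dienylketene 12 and cyclohexadienone 13.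

**11 ⇒ 8 + 9.** The bond between the carbinol carbon (future C8) and the pyranone carbon (future C8a) is cut, giving 2-aryl-4-pyranone 8 and dimethyl squarate 9.
- Attachment at pyranone C6 rather than C5 is preferred, because C6–H can be removed directly by base (via lithio species 10), whereas C5 would need a regioselective halogenation and a halogen–metal exchange.
- Both carbonyls of 9 are equivalent, so the addition has no regiochemistry.
- The forward step needs clean C6 deprotonation and 1,2-addition.

**8 ⇒ 5 + 6.** The pyranone bonds C2–C3 and O1–C6 are cut, giving acid chloride 5 and (E)-4-methoxybut-3-en-2-one 6, joined through diketone 7. This is preferred over arylating a preformed halopyranone because it gives the 6-unsubstituted pyranone directly from a commercial C4 unit. The forward step is a C-acylation of a kinetic enolate and an acid-catalysed ring closure.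

**5 ⇒ 4 ⇒ 1 + 2.** These are functional-group changes only. Acid chloride 5 comes from acid 4, which comes from commercial 3-hydroxy-4,5-dimethoxybenzoic acid 1 and benzyl bromide 2 through benzyl ester 3. The 3-OH/4,5-OMe pattern is bought with 1, so the B-ring differentiation costs one benzylation.

## Roads not taken

**Alternative 1:** The obvious cut is through the C ring (O1–C2 and C2–C3).
- Forward key step: Claisen–Schmidt condensation of 1-(2-hydroxy-3,4,5,6-tetramethoxyphenyl)ethan-1-one A1 with 3-(benzyloxy)-4,5-dimethoxybenzaldehyde A2 to chalcone A3, then I2/DMSO oxidative cyclization to 15. The Baker–Venkataraman variant is equivalent.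
- Why the chosen plan is better: this route forms only the easiest ring. All the difficulty sits in A1, whose pentaoxygenated ring must be built by serial arene oxygenation and selective demethylation. In the chosen plan the four oxygenated carbons arrive in one commercial C4 unit and the A ring is made in one operation.

**Alternative 2:** A three-component cut of C4–C4a, C3–C4 and O1–C2.
- Forward key step: palladium-catalysed carbonylative Sonogashira annulation of 2-iodo-3,4,5,6-tetramethoxyphenol A4, CO and 1-(benzyloxy)-5-ethynyl-2,3-dimethoxybenzene A5 to 15.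
- Why the chosen plan is better: A4 is no easier to make than A1 and needs a regiospecific iodination on top. Oxidative addition and CO insertion at a di-ortho-substituted, electron-rich aryl iodide are slow. The 6-endo closure must be steered against 5-exo closure. The multicomponent step again builds only the C ring.

**Alternative 3:** A cut of the C2–C1' bond, with the B ring attached last.
- Forward key step: C2–H arylation (oxidative Heck type) of 5,6,7,8-tetramethoxy-4H-chromen-4-one A6 with arylboronate A7, where A6 would come from the same squarate annulation on the parent 4-pyranone.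
- Why the chosen plan is better: this adds a C–C bond-forming step after the annulation, and the arylation competes with conjugate addition and needs a stoichiometric oxidant. The parent pyranone has two equivalent α-oxy C–H bonds and two open electrophilic positions, so its mono-lithiation is less clean. A7 needs its own two steps. In the chosen route the aryl group is in place first and blocks C2, so only C6–H can be metalated.

Key step: step 5

## Route

Step 1
Reactants: 1 3-hydroxy-4,5-dimethoxybenzoic acid; 2 benzyl bromide
Product: 4 3-(benzyloxy)-4,5-dimethoxybenzoic acid, via benzyl ester 3 (not isolated)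
Conditions: BnBr (2.3 equiv), K2CO3, DMF, 60 °C; then 2 M NaOH, MeOH, 65 °C; HCl
Reagents that add atoms: sodium hydroxide, [Na+].[OH-]
Why: Williamson alkylation of phenoxide and carboxylate, then saponification of the benzyl ester only, since the aryl benzyl ether is inert to hydroxide; the carboxyl OH oxygen of 4 comes from hydroxide (acyl–oxygen cleavage).

Step 2
Reactants: 4 3-(benzyloxy)-4,5-dimethoxybenzoic acid
Product: 5 3-(benzyloxy)-4,5-dimethoxybenzoyl chloride
Conditions: (COCl)2, DMF (cat.), CH2Cl2, 0 °C to rt; evaporate, use crude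
Reagents that add atoms: oxalyl chloride, ClC(=O)C(=O)Cl
Why: Acid chloride formation through the Vilsmeier-type chloroiminium species; no Lewis acid is present, so the benzyl and methyl ethers should be untouched.

Step 3
Reactants: 5 3-(benzyloxy)-4,5-dimethoxybenzoyl chloride; 6 (E)-4-methoxybut-3-en-2-one
Product: 8 2-[3-(benzyloxy)-4,5-dimethoxyphenyl]-4H-pyran-4-one, via enolized diketone 7 (not isolated)
Conditions: 6 (2.1 equiv), LiHMDS (2.1 equiv), THF, −78 °C; then 5, −78 °C; NH4Cl; then TFA (cat.), CH2Cl2, rt
Reagents that add atoms: none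
Why: Crossed Claisen C-acylation of the kinetic methyl enolate of 6, the second equivalent of enolate taking up the acidic diketone proton; acid then promotes 6-endo oxa-Michael addition of the enol oxygen and loss of methanol to give the γ-pyrone.

Step 4
Reactants: 8 2-[3-(benzyloxy)-4,5-dimethoxyphenyl]-4H-pyran-4-one; 9 dimethyl squarate (3,4-dimethoxycyclobut-3-ene-1,2-dione)
Product: 11 (±)-4-{6-[3-(benzyloxy)-4,5-dimethoxyphenyl]-4-oxo-4H-pyran-2-yl}-4-hydroxy-2,3-dimethoxycyclobut-2-en-1-one, via 6-lithiopyranone 10 (not isolated)
Conditions: LiTMP (1.1 equiv, from TMP and n-BuLi), THF, −78 °C, 8 added to the base; then 9 (1.3 equiv), −78 °C; NH4Cl at −78 °C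
Reagents that add atoms: none
Why: C6–H is the only α-oxy vinylic C–H of 8 (C2 is blocked by the aryl group) and should be the kinetically most acidic, as in the C2-lithiation of chromones, while the hindered amide avoids conjugate addition. The α-alkoxyvinyllithium 10 should add 1,2 to one of the two equivalent carbonyls of 9, as furyl- and 1-alkoxyvinyllithiums do. The new carbinol stereocentre forms as a racemate and is erased in step 5.

Step 5
Reactants: 11 (±)-4-{6-[3-(benzyloxy)-4,5-dimethoxyphenyl]-4-oxo-4H-pyran-2-yl}-4-hydroxy-2,3-dimethoxycyclobut-2-en-1-one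
Product: 14 2-[3-(benzyloxy)-4,5-dimethoxyphenyl]-5,8-dihydroxy-6,7-dimethoxy-4H-chromen-4-one, via dienylketene 12 (not isolated), via cyclohexadienone 13 (not isolated)
Conditions: p-xylene (degassed, 0.02 M), 138 °C, Ar
Reagents that add atoms: none
Why: Heating opens the cyclobutenone by a conrotatory 4π electrocyclic reaction in which the C4 hydroxyl, as the donor substituent, rotates outward, so the pyranyl group ends up cis to the ketene in (Z)-dienylketene 12. A 6π electrocyclization of 12 then joins the ketene carbon to C3 of the pyran-2-yl group (the future C5–C4a bond) and closes the six-membered A ring in 13. The C4a proton of 13 lies between two carbonyl groups and should move at once to the C5 oxygen, so aromatization to hydroquinone 14 makes the sequence irreversible. The closest known reaction type is the thermal ring expansion of 4-aryl-, 4-alkenyl- and 4-heteroaryl-4-hydroxycyclobutenones made from squarate esters (Moore rearrangement), known also for 2-furyl and cyclic 1-alkoxyvinyl substituents. No stereocentre is created: the racemic centres of 11 and 13 disappear on aromatization. Regiochemistry needs no control, because the carbinol-bearing pyranone carbon is flanked only by O1 and by the C3–H carbon, so the ketene has a single carbon terminus; that carbon is the nucleophilic β-carbon of the enol ether, matched to the electrophilic ketene. Lactonization to a butenolide is excluded by the outward position of the hydroxyl, and intermolecular ketene trapping and oxidation of 14 are held back by high dilution and exclusion of air.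

Step 6
Reactants: 14 2-[3-(benzyloxy)-4,5-dimethoxyphenyl]-5,8-dihydroxy-6,7-dimethoxy-4H-chromen-4-one
Product: 15 2-[3-(benzyloxy)-4,5-dimethoxyphenyl]-5,6,7,8-tetramethoxy-4H-chromen-4-one
Conditions: Me2SO4 (excess), K2CO3, acetone, reflux, N2
Reagents that add atoms: dimethyl sulfate, COS(=O)(=O)OC
Why: Williamson O-methylation of both phenols; excess reagent and reflux are the standard answer to the chelated C5–OH, exclusion of air keeps the hydroquinone from oxidizing, and the benzyl ether keeps the 3'-oxygen out of the methylation.

Step 7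
Reactants: 15 2-[3-(benzyloxy)-4,5-dimethoxyphenyl]-5,6,7,8-tetramethoxy-4H-chromen-4-one
Product: 16 2-(3-hydroxy-4,5-dimethoxyphenyl)-5,6,7,8-tetramethoxy-4H-chromen-4-one (3'-hydroxy-5,6,7,8,4',5'-hexamethoxyflavone)
Conditions: H2 (1 atm), 10% Pd/C, EtOAc–MeOH, rt
Reagents that add atoms: none
Why: Catalytic hydrogenolysis of the aryl benzyl ether; the conjugated C2=C3 bond of a flavone is reduced much more slowly, and the neutral conditions leave the 5-OMe intact.

## Compound list

1 | 3-hydroxy-4,5-dimethoxybenzoic acid | COc1cc(C(=O)O)cc(O)c1OC | starting material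
2 | benzyl bromide | BrCc1ccccc1 | starting material
3 | benzyl 3-(benzyloxy)-4,5-dimethoxybenzoate | COc1cc(C(=O)OCc2ccccc2)cc(OCc2ccccc2)c1OC | intermediate
4 | 3-(benzyloxy)-4,5-dimethoxybenzoic acid | COc1cc(C(=O)O)cc(OCc2ccccc2)c1OC | intermediate
5 | 3-(benzyloxy)-4,5-dimethoxybenzoyl chloride | COc1cc(C(Cl)=O)cc(OCc2ccccc2)c1OC | intermediate
6 | (E)-4-methoxybut-3-en-2-one | CO/C=C/C(C)=O | starting material
7 | (E)-1-[3-(benzyloxy)-4,5-dimethoxyphenyl]-5-methoxypent-4-ene-1,3-dione (largely enolized) | COc1cc(C(=O)CC(=O)/C=C/OC)cc(OCc2ccccc2)c1OC | intermediate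
8 | 2-[3-(benzyloxy)-4,5-dimethoxyphenyl]-4H-pyran-4-one | COc1cc(-c2cc(=O)cco2)cc(OCc2ccccc2)c1OC | intermediate
9 | dimethyl squarate (3,4-dimethoxycyclobut-3-ene-1,2-dione) | COC1=C(OC)C(=O)C1=O | starting material
10 | {6-[3-(benzyloxy)-4,5-dimethoxyphenyl]-4-oxo-4H-pyran-2-yl}lithium | [Li]c1cc(=O)cc(-c2cc(OC)c(OC)c(OCc3ccccc3)c2)o1 | intermediate
11 | (±)-4-{6-[3-(benzyloxy)-4,5-dimethoxyphenyl]-4-oxo-4H-pyran-2-yl}-4-hydroxy-2,3-dimethoxycyclobut-2-en-1-one | COC1=C(OC)C(O)(c2cc(=O)cc(-c3cc(OC)c(OC)c(OCc4ccccc4)c3)o2)C1=O | intermediate
12 | (Z)-4-{6-[3-(benzyloxy)-4,5-dimethoxyphenyl]-4-oxo-4H-pyran-2-yl}-4-hydroxy-2,3-dimethoxybuta-1,3-dien-1-one | COC(=C=O)/C(OC)=C(/O)c1cc(=O)cc(-c2cc(OC)c(OC)c(OCc3ccccc3)c2)o1 | intermediate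
13 | (±)-2-[3-(benzyloxy)-4,5-dimethoxyphenyl]-8-hydroxy-6,7-dimethoxy-4aH-chromene-4,5-dione | COC1=C(OC)C(=O)C2C(=O)C=C(c3cc(OC)c(OC)c(OCc4ccccc4)c3)OC2=C1O | intermediate
14 | 2-[3-(benzyloxy)-4,5-dimethoxyphenyl]-5,8-dihydroxy-6,7-dimethoxy-4H-chromen-4-one | COc1cc(-c2cc(=O)c3c(O)c(OC)c(OC)c(O)c3o2)cc(OCc2ccccc2)c1OC | intermediate
15 | 2-[3-(benzyloxy)-4,5-dimethoxyphenyl]-5,6,7,8-tetramethoxy-4H-chromen-4-one | COc1cc(-c2cc(=O)c3c(OC)c(OC)c(OC)c(OC)c3o2)cc(OCc2ccccc2)c1OC | intermediate
16 | 2-(3-hydroxy-4,5-dimethoxyphenyl)-5,6,7,8-tetramethoxy-4H-chromen-4-one | COc1cc(-c2cc(=O)c3c(OC)c(OC)c(OC)c(OC)c3o2)cc(O)c1OC | target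

## Step count and risk

Total step count: 7. Longest linear sequence: 7 steps (1 to 16); compounds 2, 6 and 9 are purchased.

**Step 5 (key step).**
- What may go wrong: diversion of the dienylketene before ring closure. Closure onto the pyranone interrupts the cross-conjugated 4-pyranone π-system in 13, so it may be slower than in the furyl or alkoxyvinyl cases. Intermolecular trapping of the ketene by hydroxyl groups, or oxidation of the electron-rich hydroquinone by traces of air at 138 °C, could then take over.
- Fallback (sets out from 9 and 5, returns at 15): the A ring is made first on a carbonyl-free partner and the C ring is closed classically.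
  - 1-Methoxyvinyllithium (methyl vinyl ether, t-BuLi, THF) is added to 9 to give 4-hydroxy-2,3-dimethoxy-4-(1-methoxyethenyl)cyclobut-2-en-1-one F1.
  - Thermolysis of F1 in p-xylene should give 2,3,5-trimethoxybenzene-1,4-diol F2.
  - Methylation (Me2SO4, K2CO3, acetone) gives pentamethoxybenzene F3.
  - Friedel–Crafts acetylation with ortho-demethylation (AcCl, AlCl3) gives 1-(2-hydroxy-3,4,5,6-tetramethoxyphenyl)ethan-1-one F4, the same compound as A1.
  - O-Acylation with 5 (pyridine) gives 2-acetyl-3,4,5,6-tetramethoxyphenyl 3-(benzyloxy)-4,5-dimethoxybenzoate F5.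
  - Baker–Venkataraman rearrangement (KOH, pyridine) gives 1-[3-(benzyloxy)-4,5-dimethoxyphenyl]-3-(2-hydroxy-3,4,5,6-tetramethoxyphenyl)propane-1,3-dione F6.
  - Cyclodehydration (H2SO4, AcOH) gives 15.

**Step 4.**
- What may go wrong: self-condensation or ring cleavage of the lithiated pyranone before it meets the squarate, conjugate addition of the amide at C6, or addition–elimination at the vinylogous ester of 9 instead of 1,2-addition.
- Fallback (sets out from 8, returns at 14): the other carbon of the same double bond is used, with a less basic organometallic.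
  - Amine-mediated α-iodination (I2, pyridine, CH2Cl2), expected at C5 because that carbon lies next to the unhindered C6–H position, gives 2-[3-(benzyloxy)-4,5-dimethoxyphenyl]-5-iodo-4H-pyran-4-one F7.
  - Iodine–magnesium exchange (i-PrMgCl·LiCl, THF, −40 °C) gives {6-[3-(benzyloxy)-4,5-dimethoxyphenyl]-4-oxo-4H-pyran-3-yl}magnesium chloride F8, which is not isolated.
  - Addition of F8 to 9 gives the regioisomeric carbinol (±)-4-{6-[3-(benzyloxy)-4,5-dimethoxyphenyl]-4-oxo-4H-pyran-3-yl}-4-hydroxy-2,3-dimethoxycyclobut-2-en-1-one F9.
  - Thermolysis of F9 as in step 5 closes the ring at the O-bearing C2–H of the pyranone. Because the squarate-derived C4 unit is symmetric end to end, this gives the same hydroquinone 14.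

**Step 6.**
- What may go wrong: aerial oxidation of the hydroquinone dianion under the basic conditions, and incomplete methylation of the chelated C5–OH.
- Fallback (sets out from 14, returns at 15): the oxidation is made deliberate. Ag2O in CH2Cl2 converts 14 into the air-stable, purifiable quinone 2-[3-(benzyloxy)-4,5-dimethoxyphenyl]-6,7-dimethoxy-4H-chromene-4,5,8-trione F10. Reductive methylation under phase transfer (Na2S2O4, Bu4NBr, aq. KOH/THF, then Me2SO4, N2) gives 15.

**Step 3.**
- What may go wrong: O-acylation or double acylation of the enolate, and self-condensation of the sensitive enolate of 6.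
- Fallback (sets out from 5, returns at 8): the pyranone carbons are added in a different order.
  - 5 acylates the lithium enolate of acetone (LiHMDS, THF, −78 °C) to give 1-[3-(benzyloxy)-4,5-dimethoxyphenyl]butane-1,3-dione F11.
  - The dianion of F11 (LDA, 2.2 equiv) is formylated at the terminal methyl group with ethyl formate to give 5-[3-(benzyloxy)-4,5-dimethoxyphenyl]-3,5-dioxopentanal F12.
  - Acid (TFA) closes F12 with loss of water to 8.

## Further compounds

F1 | step 5 | 4-hydroxy-2,3-dimethoxy-4-(1-methoxyethenyl)cyclobut-2-en-1-one | C=C(OC)C1(O)C(OC)=C(OC)C1=O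
F2 | step 5 | 2,3,5-trimethoxybenzene-1,4-diol | COc1cc(O)c(OC)c(OC)c1O
F3 | step 5 | pentamethoxybenzene | COc1cc(OC)c(OC)c(OC)c1OC
F4 | step 5 | 1-(2-hydroxy-3,4,5,6-tetramethoxyphenyl)ethan-1-one | CC(=O)c1c(O)c(OC)c(OC)c(OC)c1OC
F5 | step 5 | 2-acetyl-3,4,5,6-tetramethoxyphenyl 3-(benzyloxy)-4,5-dimethoxybenzoate | CC(=O)c1c(OC(=O)c2cc(OC)c(OC)c(OCc3ccccc3)c2)c(OC)c(OC)c(OC)c1OC
F6 | step 5 | 1-[3-(benzyloxy)-4,5-dimethoxyphenyl]-3-(2-hydroxy-3,4,5,6-tetramethoxyphenyl)propane-1,3-dione | COc1cc(C(=O)CC(=O)c2c(O)c(OC)c(OC)c(OC)c2OC)cc(OCc2ccccc2)c1OC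
F7 | step 4 | 2-[3-(benzyloxy)-4,5-dimethoxyphenyl]-5-iodo-4H-pyran-4-one | COc1cc(-c2cc(=O)c(I)co2)cc(OCc2ccccc2)c1OC
F8 | step 4 | {6-[3-(benzyloxy)-4,5-dimethoxyphenyl]-4-oxo-4H-pyran-3-yl}magnesium chloride | COc1cc(-c2cc(=O)c([Mg]Cl)co2)cc(OCc2ccccc2)c1OC
F9 | step 4 | (±)-4-{6-[3-(benzyloxy)-4,5-dimethoxyphenyl]-4-oxo-4H-pyran-3-yl}-4-hydroxy-2,3-dimethoxycyclobut-2-en-1-one | COC1=C(OC)C(O)(c2coc(-c3cc(OC)c(OC)c(OCc4ccccc4)c3)cc2=O)C1=O
F10 | step 6 | 2-[3-(benzyloxy)-4,5-dimethoxyphenyl]-6,7-dimethoxy-4H-chromene-4,5,8-trione | COC1=C(OC)C(=O)c2oc(-c3cc(OC)c(OC)c(OCc4ccccc4)c3)cc(=O)c2C1=O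
F11 | step 3 | 1-[3-(benzyloxy)-4,5-dimethoxyphenyl]butane-1,3-dione | COc1cc(C(=O)CC(C)=O)cc(OCc2ccccc2)c1OC
F12 | step 3 | 5-[3-(benzyloxy)-4,5-dimethoxyphenyl]-3,5-dioxopentanal | COc1cc(C(=O)CC(=O)CC=O)cc(OCc2ccccc2)c1OC
A1 | alternative 1 | 1-(2-hydroxy-3,4,5,6-tetramethoxyphenyl)ethan-1-one | CC(=O)c1c(O)c(OC)c(OC)c(OC)c1OC
A2 | alternative 1 | 3-(benzyloxy)-4,5-dimethoxybenzaldehyde | COc1cc(C=O)cc(OCc2ccccc2)c1OC
A3 | alternative 1 | (E)-3-[3-(benzyloxy)-4,5-dimethoxyphenyl]-1-(2-hydroxy-3,4,5,6-tetramethoxyphenyl)prop-2-en-1-one | COc1cc(/C=C/C(=O)c2c(O)c(OC)c(OC)c(OC)c2OC)cc(OCc2ccccc2)c1OC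
A4 | alternative 2 | 2-iodo-3,4,5,6-tetramethoxyphenol | COc1c(O)c(I)c(OC)c(OC)c1OC
A5 | alternative 2 | 1-(benzyloxy)-5-ethynyl-2,3-dimethoxybenzene | COc1cc(C#C)cc(OCc2ccccc2)c1OC
A6 | alternative 3 | 5,6,7,8-tetramethoxy-4H-chromen-4-one | O=c1ccoc2c(OC)c(OC)c(OC)c(OC)c12
A7 | alternative 3 | 2-[3-(benzyloxy)-4,5-dimethoxyphenyl]-4,4,5,5-tetramethyl-1,3,2-dioxaborolane | COc1cc(B2OC(C)(C)C(C)(C)O2)cc(OCc2ccccc2)c1OC
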